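The octamer is traced back to its twenty-fold methyl ether. That ether comes from a hexabromide in which C2 and C6 of rings C, E and G, the carbons flanking the ether carbon C1, bear bromine instead of oxygen. One copper-mediated methoxylation converts all six C–Br bonds into C–OMe bonds once the seven diaryl ethers are in place. The hexabromide is grown from ring H by three additions of a single two-ring building block. This block is a tosyl-protected trimethoxycatechol ring, joined by SNAr to a dibromophenyl ring that carries an aryl(trimethoxyphenyl)iodonium group. Ring A is added last as an aryne. All oxidants are confined to the building block.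

Key step: step 17

**Remarks before the steps**
- **Lettering:** rings A to H run from the 3,5-dioxygenated end ring to the 2,4,6-trioxygenated end ring. In B, D and F, C1 bears the oxygen to the preceding ring and C2 the oxygen to the following ring. In C, E and G, C1 bears the oxygen from the preceding ring and C4 the oxygen to the following ring.
- **Structure check:** eight rings, seven bridging oxygens, twenty hydroxyl groups, no stereocentre. The hexabromide carries fourteen methoxy groups and the permethyl ether twenty.
- **Oxygen count:** only seven bridging oxygens exist. Here B, D and F each supply two (one from the phenol 1, one from step 5) and H supplies one. Rings C, E, G and A therefore enter as electrophiles without oxygen at the bridging carbons. A hydroquinone unit for C, E and G combined with phenols for every other ring would bring too many oxygens.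
- **Oxidation-prone rings:** the bromines protect only C, E and G. Rings A, B, D, F and H stay electron-rich, so the growing chain is exposed only to base, fluoride and the iodonium salt.
- **Assumption:** 2 and 14 are taken as catalogue compounds.

**Step 1**
Reactants: 1 3,4,5-trimethoxyphenol; 2 1,3-dibromo-2-fluoro-5-nitrobenzene
Product: 3 1,3-dibromo-5-nitro-2-(3,4,5-trimethoxyphenoxy)benzene
Conditions: K2CO3, DMF, 60 °C, N2
Reagents that add atoms: none
Why: Nucleophilic aromatic substitution by addition–elimination, in which the fluoride of 2 (para to the nitro group, flanked by two withdrawing bromines) is displaced by the unhindered phenoxide of 1 while the meta bromines stay, so the crowded ether is made while the phenol ring still has two free ortho positions.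

**Step 2**
Reactants: 3 1,3-dibromo-5-nitro-2-(3,4,5-trimethoxyphenoxy)benzene
Product: 4 3,5-dibromo-4-(3,4,5-trimethoxyphenoxy)aniline
Conditions: Fe powder, NH4Cl, EtOH/H2O, 80 °C
Reagents that add atoms: none
Why: Béchamp-type iron reduction of a nitroarene by stepwise electron and proton transfer, which leaves aryl bromides and aryl ethers alone.

**Step 3**
Reactants: 4 3,5-dibromo-4-(3,4,5-trimethoxyphenoxy)aniline
Product: 6 1,3-dibromo-5-iodo-2-(3,4,5-trimethoxyphenoxy)benzene, via diazonium tosylate 5 (not isolated)
Conditions: NaNO2, TsOH·H2O, MeCN/H2O, 0 °C; H2NSO3H; then KI, 0 °C → rt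
Reagents that add atoms: potassium iodide [K+].[I-]; sodium nitrite (second nitrogen of 5) [Na+].[O-]N=O; 4-methylbenzenesulfonic acid (counter-ion of 5) Cc1ccc(cc1)S(=O)(=O)O
Why: Sandmeyer-type iodo-dediazoniation without copper, in which iodide reduces the diazonium ion and traps the aryl radical, and in which surplus nitrite is destroyed before KI is added so that no oxidative iodination of the trimethoxylated ring can start.

**Step 4**
Reactants: 6 1,3-dibromo-5-iodo-2-(3,4,5-trimethoxyphenoxy)benzene
Product: 8 6-(2,6-dibromo-4-iodophenoxy)-2,3,4-trimethoxybenzaldehyde, via iminium dichlorophosphate 7 (not isolated)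
Conditions: POCl3, DMF, 75 °C; then H2O, 0 °C → rt
Reagents that add atoms: N,N-dimethylformamide CN(C)C=O; water O; phosphoryl chloride (counter-ion of 7) O=P(Cl)(Cl)Cl
Why: Vilsmeier–Haack formylation, in which the two free positions of the trimethoxyphenoxy ring are equivalent and activated by three ortho/para oxygens, so one regioisomer should form, the formyl group stops a second attack and the trihalogenated ring is inert.

**Step 5**
Reactants: 8 6-(2,6-dibromo-4-iodophenoxy)-2,3,4-trimethoxybenzaldehyde
Product: 10 6-(2,6-dibromo-4-iodophenoxy)-2,3,4-trimethoxyphenol, via aryl formate 9 (not isolated)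
Conditions: mCPBA, CH2Cl2, 0 °C → rt; then K2CO3 (cat.), MeOH, rt, Ar
Reagents that add atoms: 3-chloroperoxybenzoic acid OOC(=O)c1cccc(Cl)c1
Why: Baeyer–Villiger (Dakin-type) oxidation, in which the electron-rich aryl group with two ortho oxygens migrates in the Criegee adduct and methanolysis frees the phenol; the nitro group is already gone, so the new phenoxide cannot start a Smiles migration of the halogenated ring.

**Step 6**
Reactants: 10 6-(2,6-dibromo-4-iodophenoxy)-2,3,4-trimethoxyphenol
Product: 11 6-(2,6-dibromo-4-iodophenoxy)-2,3,4-trimethoxyphenyl 4-methylbenzenesulfonate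
Conditions: TsCl, Et3N, DMAP (cat.), CH2Cl2, 0 °C → rt
Reagents that add atoms: 4-methylbenzenesulfonyl chloride Cc1ccc(cc1)S(=O)(=O)Cl
Why: DMAP-catalysed sulfonylation of a phenol, giving a tosylate that masks the C1 oxygen, cannot migrate, resists phenoxides and lowers the electron density of the ring for step 7.

**Step 7**
Reactants: 11 6-(2,6-dibromo-4-iodophenoxy)-2,3,4-trimethoxyphenyl 4-methylbenzenesulfonate
Product: 13 {3,5-dibromo-4-[2-(tosyloxy)-3,4,5-trimethoxyphenoxy]phenyl}(2,4,6-trimethoxyphenyl)iodonium tosylate, via (diacetoxyiodo)arene 12 (not isolated)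
Conditions: mCPBA, AcOH, 50 °C; evaporate; then 1,3,5-trimethoxybenzene, TsOH·H2O, MeCN, rt
Reagents that add atoms: 1,3,5-trimethoxybenzene COc1cc(OC)cc(OC)c1; 4-methylbenzenesulfonic acid Cc1ccc(cc1)S(=O)(=O)O; acetic acid (ligands of 12) CC(=O)O
Why: Known two-stage diaryliodonium synthesis (peracid oxidation of the aryl iodide to the diacetate, then acid-triggered electrophilic aromatic substitution), in which the far more nucleophilic trimethoxybenzene is already present when the trivalent iodine becomes electrophilic and should outcompete the tosylate-deactivated ring.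

**Step 8**
Reactants: 14 2,4,6-trimethoxyphenol; 13 iodonium tosylate building block
Product: 15 trimer tosylate (rings F–G–H) 6-[2,6-dibromo-4-(2,4,6-trimethoxyphenoxy)phenoxy]-2,3,4-trimethoxyphenyl 4-methylbenzenesulfonate
Conditions: 14, KOt-Bu (slight deficit), THF, 0 °C, Ar; then 13, 40 °C, dark
Reagents that add atoms: none
Why: Metal-free O-arylation of a phenoxide with an unsymmetrical diaryliodonium salt (ligand exchange at iodine, then ligand coupling), in which the more electron-poor bromine-bearing aryl group is transferred, the trimethoxyphenyl group leaves as its iodide, di-ortho-substituted phenols are accepted, and aryl bromides and the tosylate are spared.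

**Step 9**
Reactants: 15 trimer tosylate
Product: 16 trimer phenol (rings F–G–H) 6-[2,6-dibromo-4-(2,4,6-trimethoxyphenoxy)phenoxy]-2,3,4-trimethoxyphenol
Conditions: KOH, EtOH/THF/H2O, 70 °C, Ar; then aq. HCl
Reagents that add atoms: none
Why: Alkaline hydrolysis of an aryl sulfonate by attack of hydroxide at sulfur, under which unactivated aryl bromides, diaryl ethers and methyl ethers are inert.

**Step 10**
Reactants: 16 trimer phenol; 13 iodonium tosylate building block
Product: 17 pentamer tosylate (rings D–H, C1 oxygen of ring D tosylated)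
Conditions: 16, KOt-Bu (slight deficit), THF, 0 °C, Ar; then 13, 40 °C, dark
Reagents that add atoms: none
Why: Same diaryliodonium O-arylation as in step 8, in which the phenoxide at C1 of ring F is flanked by methoxy and aryloxy but the transferred carbon C4 of ring E has only hydrogen neighbours, so the new ether carries ortho substituents on one side only.

**Step 11**
Reactants: 17 pentamer tosylate
Product: 18 pentamer phenol (rings D–H, free hydroxyl at C1 of ring D)
Conditions: KOH, EtOH/THF/H2O, 70 °C, Ar; then aq. HCl
Reagents that add atoms: none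
Why: Alkaline sulfonate hydrolysis as in step 9, with no ring in the chain carrying a group that would activate a bromide or an ether carbon toward hydroxide.

**Step 12**
Reactants: 18 pentamer phenol; 13 iodonium tosylate building block
Product: 19 heptamer tosylate (rings B–H, C1 oxygen of ring B tosylated)
Conditions: 18, KOt-Bu (slight deficit), THF, 0 °C, Ar; then 13, 40 °C, dark
Reagents that add atoms: none
Why: Third diaryliodonium O-arylation of the same type, in which the reacting site is locally identical to that of step 10, so chain length should affect only solubility.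

**Step 13**
Reactants: 19 heptamer tosylate
Product: 20 heptamer phenol (rings B–H, free hydroxyl at C1 of ring B)
Conditions: KOH, EtOH/THF/H2O, 70 °C, Ar; then aq. HCl
Reagents that add atoms: none
Why: Alkaline sulfonate hydrolysis as in steps 9 and 11.

**Step 14**
Reactants: 21 3,5-dimethoxyphenol
Product: 22 2-bromo-3,5-dimethoxyphenol
Conditions: NBS, i-Pr2NH (cat.), CH2Cl2, −78 → 0 °C
Reagents that add atoms: N-bromosuccinimide O=C1CCC(=O)N1Br
Why: Amine-mediated ortho-selective electrophilic bromination of a phenol, in which the N-bromoamine is delivered through a hydrogen bond to the hydroxyl group and so favours C2 over the more crowded C4 between the two methoxy groups.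

**Step 15**
Reactants: 22 2-bromo-3,5-dimethoxyphenol
Product: 25 3,5-dimethoxy-2-(trimethylsilyl)phenyl trifluoromethanesulfonate, via trimethylsilyl ether 23 (not isolated), via lithium silylphenolate 24 (not isolated)
Conditions: (Me3Si)2NH, THF, 65 °C, evaporate; n-BuLi, THF, −78 °C; then Tf2O, −78 → 0 °C
Reagents that add atoms: hexamethyldisilazane C[Si](C)(C)N[Si](C)(C)C; trifluoromethanesulfonic anhydride O=S(=O)(OS(=O)(=O)C(F)(F)F)C(F)(F)F; n-butyllithium (lithium of 24) [Li]CCCC
Why: Standard route to o-silylaryl triflates by O-silylation, bromine–lithium exchange, anionic shift of silicon from oxygen to carbon (retro-Brook rearrangement) and triflation of the released phenolate.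

**Step 16**
Reactants: 20 heptamer phenol; 25 3,5-dimethoxy-2-(trimethylsilyl)phenyl trifluoromethanesulfonate
Product: 27 hexabromo octamer (rings C, E, G 2,6-dibrominated; fourteen methoxy groups), via 3,5-dimethoxybenzyne 26 (not isolated)
Conditions: CsF, MeCN/toluene, rt, Ar
Reagents that add atoms: none
Why: Aryne O-arylation of a phenol, in which fluoride-induced 1,2-elimination gives the aryne, its C3 methoxy group directs the phenoxide to the remote aryne carbon so that protonation gives the 3,5-dimethoxyphenyl ether, and the mild metal-free conditions leave the six bromines alone.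

**Step 17**
Reactants: 27 hexabromo octamer
Product: 28 permethylated octamer (twenty-fold methyl ether of the target)
Conditions: NaOMe (5.4 M in MeOH, 6 equiv per C–Br), CuBr (0.2 equiv per C–Br), MeOAc (0.3 equiv per C–Br), DMF, 110 °C, sealed vessel, Ar
Reagents that add atoms: sodium methoxide C[O-].[Na+]
Why: This is the Ullmann-type copper-catalysed methoxylation of aryl bromides, the reaction that converts 3,5-dibromo-4-hydroxybenzaldehyde into syringaldehyde: a methoxocuprate of monovalent copper formed from CuBr and excess NaOMe inserts into a C–Br bond, and the trivalent aryl copper methoxide collapses by reductive elimination to the aryl methyl ether and CuBr. The six sites (C2 and C6 of rings C, E and G) sit on three separate rings and react independently, so the step is six repeats of one known event; no ring is closed and no stereocentre is made. The selectivity needed is substitution over hydrodebromination and over cleavage of the seven diaryl ethers. Each bromine has a single ortho neighbour, the ether oxygen at C1, which can pre-coordinate copper, and its other ortho position is C–H, so every site is accessible. Concentrated methoxide in large excess, exclusion of air and water, and methyl acetate as ester co-catalyst (chosen so that no foreign alkoxide appears) should keep the copper methoxide pathway ahead of reduction. No ring carries a group that activates an ether carbon toward methoxide, and a stray O-demethylation would be harmless because step 18 removes every methyl group.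

**Step 18**
Reactants: 28 permethylated octamer
Product: 29 target CNP0319661.0 (free octamer with twenty hydroxyl groups)
Conditions: BBr3 (3 equiv per OMe), CH2Cl2, −78 °C → rt, Ar; then H2O, 0 °C; reversed-phase isolation with degassed solvents
Reagents that add atoms: none
Why: Lewis acid ether cleavage, in which BBr3 binds each methoxy oxygen and bromide removes the methyl group by SN2, whereas the diaryl ether oxygens have no sp3 carbon to lose and should survive.

**Compound list**

1 | 3,4,5-trimethoxyphenol | COc1cc(O)cc(OC)c1OC | starting material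
2 | 1,3-dibromo-2-fluoro-5-nitrobenzene | O=[N+]([O-])c1cc(Br)c(F)c(Br)c1 | starting material
3 | 1,3-dibromo-5-nitro-2-(3,4,5-trimethoxyphenoxy)benzene | COc1cc(Oc2c(Br)cc(cc2Br)[N+](=O)[O-])cc(OC)c1OC | intermediate
4 | 3,5-dibromo-4-(3,4,5-trimethoxyphenoxy)aniline | COc1cc(Oc2c(Br)cc(N)cc2Br)cc(OC)c1OC | intermediate
5 | 3,5-dibromo-4-(3,4,5-trimethoxyphenoxy)benzenediazonium tosylate (not isolated) | COc1cc(Oc2c(Br)cc(cc2Br)[N+]#N)cc(OC)c1OC.Cc1ccc(cc1)S(=O)(=O)[O-] | intermediate
6 | 1,3-dibromo-5-iodo-2-(3,4,5-trimethoxyphenoxy)benzene | COc1cc(Oc2c(Br)cc(I)cc2Br)cc(OC)c1OC | intermediate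
7 | [6-(2,6-dibromo-4-iodophenoxy)-2,3,4-trimethoxybenzylidene]dimethylammonium dichlorophosphate (not isolated) | COc1cc(Oc2c(Br)cc(I)cc2Br)c(C=[N+](C)C)c(OC)c1OC.[O-]P(=O)(Cl)Cl | intermediate
8 | 6-(2,6-dibromo-4-iodophenoxy)-2,3,4-trimethoxybenzaldehyde | COc1cc(Oc2c(Br)cc(I)cc2Br)c(C=O)c(OC)c1OC | intermediate
9 | 6-(2,6-dibromo-4-iodophenoxy)-2,3,4-trimethoxyphenyl formate (not isolated) | COc1cc(Oc2c(Br)cc(I)cc2Br)c(OC=O)c(OC)c1OC | intermediate
10 | 6-(2,6-dibromo-4-iodophenoxy)-2,3,4-trimethoxyphenol | Oc1c(Oc2c(Br)cc(I)cc2Br)cc(OC)c(OC)c1OC | intermediate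
11 | 6-(2,6-dibromo-4-iodophenoxy)-2,3,4-trimethoxyphenyl 4-methylbenzenesulfonate | Cc1ccc(cc1)S(=O)(=O)Oc1c(Oc2c(Br)cc(I)cc2Br)cc(OC)c(OC)c1OC | intermediate
12 | 6-[2,6-dibromo-4-(diacetoxyiodo)phenoxy]-2,3,4-trimethoxyphenyl 4-methylbenzenesulfonate (not isolated) | Cc1ccc(cc1)S(=O)(=O)Oc1c(Oc2c(Br)cc(I(OC(C)=O)OC(C)=O)cc2Br)cc(OC)c(OC)c1OC | intermediate
13 | {3,5-dibromo-4-[2-(tosyloxy)-3,4,5-trimethoxyphenoxy]phenyl}(2,4,6-trimethoxyphenyl)iodonium tosylate | Cc1ccc(cc1)S(=O)(=O)Oc1c(Oc2c(Br)cc([I+]c3c(OC)cc(OC)cc3OC)cc2Br)cc(OC)c(OC)c1OC.Cc1ccc(cc1)S(=O)(=O)[O-] | intermediate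
14 | 2,4,6-trimethoxyphenol | COc1cc(OC)c(O)c(OC)c1 | starting material
15 | trimer tosylate, rings F–G–H | Cc1ccc(cc1)S(=O)(=O)Oc1c(Oc2c(Br)cc(Oc3c(OC)cc(OC)cc3OC)cc2Br)cc(OC)c(OC)c1OC | intermediate
16 | trimer phenol, rings F–G–H | Oc1c(Oc2c(Br)cc(Oc3c(OC)cc(OC)cc3OC)cc2Br)cc(OC)c(OC)c1OC | intermediate
17 | pentamer tosylate, rings D–H | Cc1ccc(cc1)S(=O)(=O)Oc1c(Oc2c(Br)cc(Oc3c(Oc4c(Br)cc(Oc5c(OC)cc(OC)cc5OC)cc4Br)cc(OC)c(OC)c3OC)cc2Br)cc(OC)c(OC)c1OC | intermediate
18 | pentamer phenol, rings D–H | Oc1c(Oc2c(Br)cc(Oc3c(Oc4c(Br)cc(Oc5c(OC)cc(OC)cc5OC)cc4Br)cc(OC)c(OC)c3OC)cc2Br)cc(OC)c(OC)c1OC | intermediate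
19 | heptamer tosylate, rings B–H | Cc1ccc(cc1)S(=O)(=O)Oc1c(Oc2c(Br)cc(Oc3c(Oc4c(Br)cc(Oc5c(Oc6c(Br)cc(Oc7c(OC)cc(OC)cc7OC)cc6Br)cc(OC)c(OC)c5OC)cc4Br)cc(OC)c(OC)c3OC)cc2Br)cc(OC)c(OC)c1OC | intermediate
20 | heptamer phenol, rings B–H | Oc1c(Oc2c(Br)cc(Oc3c(Oc4c(Br)cc(Oc5c(Oc6c(Br)cc(Oc7c(OC)cc(OC)cc7OC)cc6Br)cc(OC)c(OC)c5OC)cc4Br)cc(OC)c(OC)c3OC)cc2Br)cc(OC)c(OC)c1OC | intermediate
21 | 3,5-dimethoxyphenol | COc1cc(O)cc(OC)c1 | starting material
22 | 2-bromo-3,5-dimethoxyphenol | COc1cc(O)c(Br)c(OC)c1 | intermediate
23 | (2-bromo-3,5-dimethoxyphenoxy)trimethylsilane (not isolated) | COc1cc(O[Si](C)(C)C)c(Br)c(OC)c1 | intermediate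
24 | lithium 3,5-dimethoxy-2-(trimethylsilyl)phenolate (not isolated) | COc1cc([O-])c([Si](C)(C)C)c(OC)c1.[Li+] | intermediate
25 | 3,5-dimethoxy-2-(trimethylsilyl)phenyl trifluoromethanesulfonate | COc1cc(OS(=O)(=O)C(F)(F)F)c([Si](C)(C)C)c(OC)c1 | intermediate
26 | 3,5-dimethoxybenzyne (1,2-didehydro-3,5-dimethoxybenzene, not isolated) | COC1=CC(OC)=CC#C1 | intermediate
27 | hexabromo octamer | COc1cc(OC)cc(Oc2c(Oc3c(Br)cc(Oc4c(Oc5c(Br)cc(Oc6c(Oc7c(Br)cc(Oc8c(OC)cc(OC)cc8OC)cc7Br)cc(OC)c(OC)c6OC)cc5Br)cc(OC)c(OC)c4OC)cc3Br)cc(OC)c(OC)c2OC)c1 | intermediate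
28 | permethylated octamer | COc1cc(OC)cc(Oc2c(Oc3c(OC)cc(Oc4c(Oc5c(OC)cc(Oc6c(Oc7c(OC)cc(Oc8c(OC)cc(OC)cc8OC)cc7OC)cc(OC)c(OC)c6OC)cc5OC)cc(OC)c(OC)c4OC)cc3OC)cc(OC)c(OC)c2OC)c1 | intermediate
29 | CNP0319661.0 | Oc1cc(O)cc(Oc2c(Oc3c(O)cc(Oc4c(Oc5c(O)cc(Oc6c(Oc7c(O)cc(Oc8c(O)cc(O)cc8O)cc7O)cc(O)c(O)c6O)cc5O)cc(O)c(O)c4O)cc3O)cc(O)c(O)c2O)c1 | target

**Step count:** 18 steps in total. The longest linear sequence is 16 steps (steps 1–13, then 16–18). Steps 14 and 15 form a two-step side branch. Compound 13 is made once and used three times.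

**Steps most likely to fail**

1. **Step 17.** The exchange may stall at partly substituted stages, bromine may be lost by reduction, or hot methoxide may slowly attack the ethers.
   - The fallback sets out from 27 and changes both the metal and the oxygen nucleophile.
   - Palladium-catalysed hydroxylation is used: Pd2(dba)3, 2-di-tert-butylphosphino-2',4',6'-triisopropylbiphenyl, KOH, 1,4-dioxane/H2O, 100 °C, Ar, then aq. HCl.
   - It proceeds by oxidative addition at zerovalent palladium and reductive elimination from a bulky phosphine complex, and should give the hexaphenol tetradecamethyl ether F1.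
   - F1 needs no methylation. BBr3 under the conditions of step 18 cleaves its fourteen methyl ethers, and the route is rejoined at 29.

2. **Step 7.** The peracid may over-oxidise the trimethoxylated ring, or the trivalent iodine centre may attack that ring in a second molecule before the auxiliary arene is captured.
   - The fallback sets out from 11 and reverses the polarity of salt formation, so that 11 never carries an oxidised iodine.
   - Selective iodine–magnesium exchange (i-PrMgCl·LiCl, THF, −40 °C, bromides untouched) followed by Bu3SnCl should give the tributyl arylstannane F2.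
   - Ipso-destannylation of F2 with separately made [hydroxy(tosyloxy)iodo]-4-methoxybenzene in CH2Cl2 at rt should give the aryl(4-methoxyphenyl)iodonium tosylate F3.
   - F3 replaces 13 in steps 8, 10 and 12, with the anisyl group as the non-transferred ligand. The route is rejoined at 15.

3. **Step 8** (the same applies to steps 10 and 12). Electron transfer from the very electron-rich phenoxide to the iodonium ion may oxidise the phenol instead of arylating it, or part of the auxiliary aryl group may be transferred.
   - The fallback sets out from 11 and 14 and abandons hypervalent iodine altogether.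
   - A copper-catalysed Ullmann ether synthesis is run on the aryl iodide itself: CuI, picolinic acid, K3PO4, DMSO, 80 °C, Ar.
   - It relies on the much faster reaction of the unhindered C–I bond than of the ortho-substituted C–Br bonds. The route is rejoined at 15, and with 16 or 18 in place of 14 at 17 or 19.

**Further compounds**

F1 | step 17 | hexaphenol tetradecamethyl ether (hydroxyl at C2 and C6 of rings C, E, G; all other oxygens methylated) | COc1cc(OC)cc(Oc2c(Oc3c(O)cc(Oc4c(Oc5c(O)cc(Oc6c(Oc7c(O)cc(Oc8c(OC)cc(OC)cc8OC)cc7O)cc(OC)c(OC)c6OC)cc5O)cc(OC)c(OC)c4OC)cc3O)cc(OC)c(OC)c2OC)c1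
F2 | step 7 | 6-[2,6-dibromo-4-(tributylstannyl)phenoxy]-2,3,4-trimethoxyphenyl 4-methylbenzenesulfonate | Cc1ccc(cc1)S(=O)(=O)Oc1c(Oc2c(Br)cc(cc2Br)[Sn](CCCC)(CCCC)CCCC)cc(OC)c(OC)c1OC
F3 | step 7 | {3,5-dibromo-4-[2-(tosyloxy)-3,4,5-trimethoxyphenoxy]phenyl}(4-methoxyphenyl)iodonium tosylate | Cc1ccc(cc1)S(=O)(=O)Oc1c(Oc2c(Br)cc([I+]c3ccc(OC)cc3)cc2Br)cc(OC)c(OC)c1OC.Cc1ccc(cc1)S(=O)(=O)[O-]
F0 | step 8 | none | none
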